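**Assumptions**
- The target has no stereocentres, so "single enantiomer" does not apply. The only stereo-element in the route is the transient E-chalcone (3).
- 2′,6′-Dihydroxy-4′-methoxyacetophenone (1) is taken as commercially available. If it is not, it comes from 2-hydroxy-4,6-dimethoxyacetophenone by BCl3 mono-demethylation of the ortho OMe.
- Compounds are numbered if they are substrates, intermediates, the target, or reagents that leave atoms in a product. Bases, acids, oxidants and catalysts are named in the conditions only.

## Retrosynthetic overview
1. The prenyl group comes from cross-metathesis of a 6-allyl group with 2-methyl-2-butene. The allyl group comes from Claisen rearrangement of the 5-O-allyl ether. The only open ortho position of O-5 is C6, so this avoids the usual C6/C8 prenylation problem.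
2. The isoflavone C3–aryl bond and the pyranone ring are made by a biomimetic oxidative 1,2-aryl shift of a 2′-hydroxychalcone with a hypervalent-iodine reagent (Ollis–Farkas type). This replaces both the Suzuki coupling of a 3-iodochromone and the deoxybenzoin/formylation route.
3. The symmetrical 2′,6′-dihydroxy-4′-methoxyacetophenone makes the two ortho OH groups equivalent, so the A-ring cyclisation has no regiochemical ambiguity.
4. Ring order: chalcone (acyclic), then aryl shift to the acetal, then pyranone closure, then the 6-allyl/prenyl chain. The prenyl alkene is installed last so it never meets the oxidant or the acid.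
5. The B-ring phenols are carried as benzyl ethers and removed in the last step.

## Route

**Step 1**
Reactants: 1 (2′,6′-dihydroxy-4′-methoxyacetophenone); 2 (2,4-bis(benzyloxy)benzaldehyde)
Product: 3, (E)-2′,6′-dihydroxy-4′-methoxy-2,4-bis(benzyloxy)chalcone
Conditions: KOH (aq., 5 equiv), EtOH, 0 °C to rt, 48 h; then HCl (aq.)
Reagents that add atoms: none
Why: Claisen–Schmidt aldol condensation of the phenolate-stabilised methyl ketone with a non-enolisable aldehyde gives the E-enone; no stereocentre is formed. Any chalcone/flavanone equilibration is harmless because both feed step 2.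

**Step 2**
Reactants: 3; 4 (methanol); 5 (trimethyl orthoformate)
Product: 6, 2-[2,4-bis(benzyloxy)phenyl]-1-(2,6-dihydroxy-4-methoxyphenyl)-3,3-dimethoxypropan-1-one (racemic)
Conditions: PhI(OAc)2 (1.5 equiv), H2SO4 (0.5 equiv), HC(OMe)3/MeOH (1:1), 0 °C to rt, 3 h; NaHCO3 quench
Reagents that add atoms: methanol, CO; trimethyl orthoformate, COC(OC)OC
Why: Proposed new method: the I(III) species adds to the enone alkene with MeOH at the benzylic carbon (β to the carbonyl), and the electron-rich 2,4-dialkoxyaryl group migrates 1,2 with loss of PhI (phenonium-type shift), giving an oxocarbenium that MeOH traps as the dimethyl acetal. The closest known reaction is the Tl(NO3)3 oxidative rearrangement of 2′-hydroxychalcones to isoflavone acetals. The new sp3 centre is racemic and is destroyed in step 3, so it needs no control.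

**Step 3**
Reactants: 6
Product: 7, 3-[2,4-bis(benzyloxy)phenyl]-5-hydroxy-7-methoxy-4H-chromen-4-one
Conditions: TsOH·H2O (0.2 equiv), MeOH, reflux, 3 h
Reagents that add atoms: none
Why: Acid ionises the acetal, a phenol closes onto the oxocarbenium (6-endo), and loss of two MeOH aromatises the pyranone (acetal cyclodehydration). Either ortho OH gives the same product, and the C2=C3 alkene is planar, so there is no stereochemistry.

**Step 4**
Reactants: 7; 8 (allyl bromide)
Product: 9, 5-(allyloxy)-3-[2,4-bis(benzyloxy)phenyl]-7-methoxychromen-4-one
Conditions: allyl bromide (2 equiv), K2CO3 (3 equiv), DMF, 60 °C, 12 h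
Reagents that add atoms: allyl bromide, C=CCBr
Why: Williamson O-alkylation. The chelated 5-OH is the only free phenol, and DMF/K2CO3 is enough to alkylate it.

**Step 5**
Reactants: 9
Product: 10, 6-allyl-3-[2,4-bis(benzyloxy)phenyl]-5-hydroxy-7-methoxychromen-4-one
Conditions: N,N-diethylaniline, 205 °C (sealed tube or microwave), 3 h
Reagents that add atoms: none
Why: Aromatic Claisen [3,3] rearrangement. The C4a ortho position is blocked, so the allyl group can only reach C6. Tautomerisation restores the aromatic, chelated 5-OH; no stereocentre.

**Step 6**
Reactants: 10; 11 (2-methyl-2-butene)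
Product: 12, 3-[2,4-bis(benzyloxy)phenyl]-5-hydroxy-7-methoxy-6-(3-methylbut-2-enyl)chromen-4-one
Conditions: Grubbs II (10 mol%), 1,4-benzoquinone (10 mol%), 2-methyl-2-butene (40 equiv), CH2Cl2, 40 °C, sealed, 16 h
Reagents that add atoms: 2-methyl-2-butene, CC=C(C)C (supplies the =CMe2 terminus; propene is lost)
Why: Olefin cross-metathesis converts the monosubstituted allyl alkene into the trisubstituted prenyl alkene. Benzoquinone suppresses Ru–H isomerisation of the allyl group. The enone C2=C3 is unreactive, and the prenyl alkene has no stereo-descriptor.

**Step 7**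
Reactants: 12
Product: 13, 7-O-methylluteone (target)
Conditions: BCl3 (6 equiv), pentamethylbenzene (6 equiv), CH2Cl2, −78 °C, 1 h; then MeOH at −78 °C
Reagents that add atoms: none
Why: Lewis-acid cleavage of the aryl benzyl ethers at low temperature, with pentamethylbenzene trapping the benzyl cation so that it does not alkylate the electron-rich arenes or the prenyl alkene. The 7-OMe and the chelated 5-OH are untouched at −78 °C, and nothing stereogenic is involved.

**Check against the target SMILES:** the A ring carries 7-OMe, 8-H, 6-prenyl and 5-OH with a 4-keto, 2,3-ene pyranone. The B ring is 2′,4′-dihydroxyphenyl at C3. Atom balance: 10 (C33H28O6) + C5H10 → 12 (C35H32O6) + C3H6; 12 − 2 C7H6 = C21H20O6, which is the target formula.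

## Compound list
1 | 2′,6′-dihydroxy-4′-methoxyacetophenone | CC(=O)c1c(O)cc(OC)cc1O | starting material
2 | 2,4-bis(benzyloxy)benzaldehyde | O=Cc1ccc(OCc2ccccc2)cc1OCc1ccccc1 | starting material
3 | (E)-2′,6′-dihydroxy-4′-methoxy-2,4-bis(benzyloxy)chalcone | COc1cc(O)c(C(=O)/C=C/c2ccc(OCc3ccccc3)cc2OCc2ccccc2)c(O)c1 | intermediate
4 | methanol | CO | reagent (starting material)
5 | trimethyl orthoformate | COC(OC)OC | reagent (starting material)
6 | 2-[2,4-bis(benzyloxy)phenyl]-1-(2,6-dihydroxy-4-methoxyphenyl)-3,3-dimethoxypropan-1-one (racemic) | COc1cc(O)c(C(=O)C(c2ccc(OCc3ccccc3)cc2OCc2ccccc2)C(OC)OC)c(O)c1 | intermediate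
7 | 3-[2,4-bis(benzyloxy)phenyl]-5-hydroxy-7-methoxychromen-4-one | COc1cc(O)c2c(=O)c(-c3ccc(OCc4ccccc4)cc3OCc3ccccc3)coc2c1 | intermediate
8 | allyl bromide | C=CCBr | reagent (starting material)
9 | 5-(allyloxy)-3-[2,4-bis(benzyloxy)phenyl]-7-methoxychromen-4-one | C=CCOc1cc(OC)cc2occ(-c3ccc(OCc4ccccc4)cc3OCc3ccccc3)c(=O)c12 | intermediate
10 | 6-allyl-3-[2,4-bis(benzyloxy)phenyl]-5-hydroxy-7-methoxychromen-4-one | COc1cc2occ(-c3ccc(OCc4ccccc4)cc3OCc3ccccc3)c(=O)c2c(O)c1CC=C | intermediate
11 | 2-methyl-2-butene | CC=C(C)C | reagent (starting material)
12 | 3-[2,4-bis(benzyloxy)phenyl]-5-hydroxy-7-methoxy-6-prenylchromen-4-one | COc1cc2occ(-c3ccc(OCc4ccccc4)cc3OCc3ccccc3)c(=O)c2c(O)c1CC=C(C)C | intermediate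
13 | 7-O-methylluteone (achiral) | COc1cc2occ(-c3ccc(O)cc3O)c(=O)c2c(O)c1CC=C(C)C | target

## Totals
Total steps: 7. Longest linear sequence: 7 (from 1; 2 is a commercial partner added in step 1).

## Three steps most likely to fail
1. **Step 2, I(III) oxidative aryl shift.** The free A-ring phenols or the very electron-rich B ring may be oxidised directly, and acid may cause retro-cyclisation to the flavanone.
   Fallback (changes the approach): build the C3–aryl bond by cross-coupling instead. Convert 1 to its DMF-DMA enaminone, close with I2 to 5-hydroxy-3-iodo-7-methoxychromone, then Suzuki-couple with 2,4-bis(benzyloxy)phenylboronic acid to give 7. The symmetrical A ring keeps the regiochemistry unambiguous.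
2. **Step 6, allyl to prenyl cross-metathesis.** Yields may be modest because of Ru-hydride allyl-to-propenyl isomerisation and homodimerisation.
   Fallback (changes the approach): cleave the allyl group (OsO4 cat./NaIO4) to the ArCH2CHO/lactol, then do a Wittig with isopropylidenetriphenylphosphorane (from iPrPPh3I/KOtBu) to build the prenyl chain stepwise.
3. **Step 7, BCl3 debenzylation.** The prenyl alkene may cyclise or hydrochlorinate, or the chromone/5-OH may sequester BCl3.
   Fallback (changes the order of events): debenzylate at the 6-allyl stage (10), where the terminal alkene is less acid-labile than a prenyl group. Then run the cross-metathesis last on the free polyphenol with Hoveyda–Grubbs II.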